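**Retrosynthetic overview**

1. The target is an 8-hydroxy dibenzylbutyrolactone lignan (lignan C8 = lactone C3, C8′ = C4). In nature the lactone of this class is closed by dehydrogenation of a γ-hydroxy aldehyde through its lactol, and benzylic oxygen is removed reductively.
2. C3–CH2Ar bond: benzylic C–O hydrogenolysis ⇐ aldol of the α-hydroxy lactone enediolate with O-benzylsyringaldehyde, anti to the C4 benzyl (sets the quaternary carbinol).
3. Lactone, the only ring formed (step 3): α-hydroxy lactone ⇐ lactol ⇐ γ-hydroxy aldehyde masked as its dimethyl acetal; hemiacetal closure and aerobic Cu/nitroxyl dehydrogenation in one flask.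
4. C3–C4 bond: D-proline cross-aldol of 3-(3,4-dimethoxyphenyl)propanal with glyoxal mono(dimethyl acetal) sets C4, the only reagent-controlled stereocentre.
5. The C3 oxygen comes in with the glyoxal unit, not by late oxygenation: an oxidant would attack the dibenzyl lactone enolate anti to the C4 benzyl and give the C3 epimer.

Assumption: the target is read as (3S,4S), with the C3 hydroxyl cis to the C4 benzyl and the two benzyl groups trans (the trachelogenin configuration).

**Step 1**
Reactants: 1 3-(3,4-dimethoxyphenyl)propan-1-ol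
Product: 2 3-(3,4-dimethoxyphenyl)propanal
Conditions: [Cu(MeCN)4]OTf (5 mol %), bpy (5 mol %), TEMPO (5 mol %), NMI (10 mol %), air, MeCN, rt
Reagents that add atoms: none
Why: Cu(I)/TEMPO aerobic alcohol oxidation (Stahl oxidation) takes an unhindered primary alcohol to the aldehyde without over-oxidation; no stereocentre is formed.

**Step 2**
Reactants: 2 3-(3,4-dimethoxyphenyl)propanal; 3 2,2-dimethoxyacetaldehyde (from the commercial 60 wt % aqueous solution by CH2Cl2 extraction and drying)
Product: 5 (2S,3S)-2-(3,4-dimethoxybenzyl)-4,4-dimethoxybutane-1,3-diol, via aldol aldehyde 4 (not isolated)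
Conditions: (i) D-proline (20 mol %), DMF, 4 °C, 2 added by syringe pump to 3 (3 equiv); (ii) NaBH4, MeOH, 0 °C
Reagents that add atoms: none
Why: Proline enamine cross-aldol (List–Houk model), in which non-enolisable 3 can only be the acceptor and slow addition of 2 limits self-aldol: the carboxylic acid of D-proline steers 3 onto the enamine face that gives the (2R)-aldehyde 4 (anti; the future lactone C4), and NaBH4 reduces the aldehyde at once, before C2 can epimerise, leaving the acetal untouched.

**Step 3**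
Reactants: 5 (2S,3S)-2-(3,4-dimethoxybenzyl)-4,4-dimethoxybutane-1,3-diol
Product: 7 (3S,4S)-3-hydroxy-4-(3,4-dimethoxybenzyl)dihydrofuran-2(3H)-one, via lactol 6 (not isolated)
Conditions: (i) Amberlyst-15 (H+), MeCN–H2O 4:1, 45 °C, then filter and concentrate; (ii) [Cu(MeCN)4]OTf, bpy, TEMPO (5 mol % each), NMI (10 mol %), air, MeCN, rt to 40 °C
Reagents that add atoms: water, O
Why: Acid hydrolysis of the acetal lets the γ-hydroxy aldehyde close to lactol 6, and Cu/nitroxyl aerobic dehydrogenation of that hemiacetal gives the lactone, the same lactol-to-lactone dehydrogenation by which the lignan lactone ring arises in nature (nitroxyl/O2 in place of NAD+); the TEMPO system spares the secondary C3 carbinol and no stereocentre is formed (C3 is reset in step 4).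

**Step 4**
Reactants: 7 (3S,4S)-3-hydroxy-4-(3,4-dimethoxybenzyl)dihydrofuran-2(3H)-one; 8 4-(benzyloxy)-3,5-dimethoxybenzaldehyde
Product: 10 (3R,4S)-3-{[4-(benzyloxy)-3,5-dimethoxyphenyl](hydroxy)methyl}-3-hydroxy-4-(3,4-dimethoxybenzyl)dihydrofuran-2(3H)-one (both carbinol epimers), via dilithium enediolate 9 (not isolated)
Conditions: LDA (2.2 equiv), THF, −78 to −40 °C; then 8 (1.1 equiv), −78 °C; AcOH quench at −78 °C
Reagents that add atoms: none
Why: Aldol addition of the lactone enediolate (dianion of an α-hydroxy lactone): 8 adds to planar C3 on the face anti to the C4 benzyl group (1,2-induction, as in trans-selective alkylations of β-benzylbutyrolactone enolates), so the new C–C bond is trans and the C3 oxygen cis to that benzyl; both carbinol epimers are carried on.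

**Step 5**
Reactants: 10 (3R,4S)-3-{[4-(benzyloxy)-3,5-dimethoxyphenyl](hydroxy)methyl}-3-hydroxy-4-(3,4-dimethoxybenzyl)dihydrofuran-2(3H)-one
Product: 12 (3S,4S)-3-hydroxy-3-(4-hydroxy-3,5-dimethoxybenzyl)-4-(3,4-dimethoxybenzyl)dihydrofuran-2(3H)-one, via phenol diol 11 (not isolated)
Conditions: H2 (3 atm), 10 % Pd/C, EtOAc–AcOH 9:1, 40 °C
Reagents that add atoms: none
Why: Catalytic hydrogenolysis: O-debenzylation frees the phenol and the electron-rich p-hydroxybenzylic C–O bond is then cleaved (directly or through the quinone methide, the chemical counterpart of the reductive benzylic C–O cleavages of lignan biosynthesis), which removes the only undefined centre and leaves C3 and C4 untouched.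

**Compound list**

1 | 3-(3,4-dimethoxyphenyl)propan-1-ol | COc1ccc(CCCO)cc1OC | starting material
2 | 3-(3,4-dimethoxyphenyl)propanal | COc1ccc(CCC=O)cc1OC | intermediate
3 | 2,2-dimethoxyacetaldehyde | COC(OC)C=O | starting material
4 | (2R,3S)-2-(3,4-dimethoxybenzyl)-3-hydroxy-4,4-dimethoxybutanal | COc1ccc(C[C@@H](C=O)[C@H](O)C(OC)OC)cc1OC | intermediate
5 | (2S,3S)-2-(3,4-dimethoxybenzyl)-4,4-dimethoxybutane-1,3-diol | COc1ccc(C[C@@H](CO)[C@H](O)C(OC)OC)cc1OC | intermediate
6 | (3S,4S)-4-(3,4-dimethoxybenzyl)tetrahydrofuran-2,3-diol (anomer mixture at C2) | COc1ccc(C[C@H]2COC(O)[C@H]2O)cc1OC | intermediate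
7 | (3S,4S)-3-hydroxy-4-(3,4-dimethoxybenzyl)dihydrofuran-2(3H)-one | COc1ccc(C[C@H]2COC(=O)[C@H]2O)cc1OC | intermediate
8 | 4-(benzyloxy)-3,5-dimethoxybenzaldehyde | COc1cc(C=O)cc(OC)c1OCc1ccccc1 | starting material
9 | dilithium (4S)-4-(3,4-dimethoxybenzyl)-4,5-dihydrofuran-2,3-bis(olate) | [Li+].[Li+].COc1ccc(C[C@H]2COC([O-])=C2[O-])cc1OC | intermediate
10 | (3R,4S)-3-{[4-(benzyloxy)-3,5-dimethoxyphenyl](hydroxy)methyl}-3-hydroxy-4-(3,4-dimethoxybenzyl)dihydrofuran-2(3H)-one (carbinol epimers) | COc1ccc(C[C@H]2COC(=O)[C@]2(O)C(O)c2cc(OC)c(OCc3ccccc3)c(OC)c2)cc1OC | intermediate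
11 | (3R,4S)-3-hydroxy-3-[hydroxy(4-hydroxy-3,5-dimethoxyphenyl)methyl]-4-(3,4-dimethoxybenzyl)dihydrofuran-2(3H)-one (carbinol epimers) | COc1ccc(C[C@H]2COC(=O)[C@]2(O)C(O)c2cc(OC)c(O)c(OC)c2)cc1OC | intermediate
12 | (3S,4S)-3-hydroxy-3-(4-hydroxy-3,5-dimethoxybenzyl)-4-(3,4-dimethoxybenzyl)dihydrofuran-2(3H)-one | COc1ccc(C[C@H]2COC(=O)[C@]2(O)Cc2cc(OC)c(O)c(OC)c2)cc1OC | target

**Step count**

Total steps: 5. Longest linear sequence: 5 (1 → 2 → 5 → 7 → 10 → 12).

**Steps most likely to fail, with fallbacks**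

Step 3. The one-flask acetal unmasking and aerobic dehydrogenation may stall at the methyl furanoside, may be slow for the α-substituted lactol with the hindered TEMPO catalyst, or the acid may trigger Friedel–Crafts closure onto the veratryl ring. The fallback sets out from 2 and comes back at 7, with the lactone carbonyl bought at the acid oxidation level so that no dehydrogenation is needed. Aldehyde 2 is condensed with commercial ethyl glyoxylate under the same D-proline enamine catalysis to give ethyl (2S,3R)-3-formyl-2-hydroxy-4-(3,4-dimethoxyphenyl)butanoate F1. NaBH4 at −20 °C reduces only the aldehyde to ethyl (2S,3S)-2-hydroxy-3-(hydroxymethyl)-4-(3,4-dimethoxyphenyl)butanoate F2, which lactonises with catalytic TsOH to 7.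

Step 4. The aldolate of a hindered enediolate may revert or add with poor facial control. The fallback sets out from 8, uses enediolate 9, and comes back at 12, replacing the reversible aldol by an irreversible SN2 alkylation. NaBH4 reduces 8 to [4-(benzyloxy)-3,5-dimethoxyphenyl]methanol F3, and PBr3 converts it into 4-(benzyloxy)-3,5-dimethoxybenzyl bromide F4. Alkylation of 9 with F4, again anti to the C4 benzyl, gives (3S,4S)-3-[4-(benzyloxy)-3,5-dimethoxybenzyl]-3-hydroxy-4-(3,4-dimethoxybenzyl)dihydrofuran-2(3H)-one F5. Hydrogenolysis of the benzyl ether (H2, Pd/C) then gives 12.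

Step 5. Cleavage of a benzylic C–OH bond next to a quaternary carbinol may be slow, and acid could start a semipinacol shift. The fallback sets out from 10 and comes back at 12, turning the hydroxyl into a better leaving group first. Ac2O in pyridine at 0 °C acetylates only the secondary benzylic hydroxyl, giving (RS)-[4-(benzyloxy)-3,5-dimethoxyphenyl][(3R,4S)-3-hydroxy-4-(3,4-dimethoxybenzyl)-2-oxotetrahydrofuran-3-yl]methyl acetate F6. Hydrogenation over Pd/C in neutral EtOAc removes the benzyl ether to give (RS)-(4-hydroxy-3,5-dimethoxyphenyl)[(3R,4S)-3-hydroxy-4-(3,4-dimethoxybenzyl)-2-oxotetrahydrofuran-3-yl]methyl acetate F7, whose activated benzylic C–OAc bond is cleaved in the same flask to give 12.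

**Further compounds**

F1 | step 3 | ethyl (2S,3R)-3-formyl-2-hydroxy-4-(3,4-dimethoxyphenyl)butanoate | COc1ccc(C[C@@H](C=O)[C@H](O)C(=O)OCC)cc1OC
F2 | step 3 | ethyl (2S,3S)-2-hydroxy-3-(hydroxymethyl)-4-(3,4-dimethoxyphenyl)butanoate | COc1ccc(C[C@@H](CO)[C@H](O)C(=O)OCC)cc1OC
F3 | step 4 | [4-(benzyloxy)-3,5-dimethoxyphenyl]methanol | COc1cc(CO)cc(OC)c1OCc1ccccc1
F4 | step 4 | 4-(benzyloxy)-3,5-dimethoxybenzyl bromide | COc1cc(CBr)cc(OC)c1OCc1ccccc1
F5 | step 4 | (3S,4S)-3-[4-(benzyloxy)-3,5-dimethoxybenzyl]-3-hydroxy-4-(3,4-dimethoxybenzyl)dihydrofuran-2(3H)-one | COc1ccc(C[C@H]2COC(=O)[C@]2(O)Cc2cc(OC)c(OCc3ccccc3)c(OC)c2)cc1OC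
F6 | step 5 | (RS)-[4-(benzyloxy)-3,5-dimethoxyphenyl][(3R,4S)-3-hydroxy-4-(3,4-dimethoxybenzyl)-2-oxotetrahydrofuran-3-yl]methyl acetate | COc1ccc(C[C@H]2COC(=O)[C@]2(O)C(OC(C)=O)c2cc(OC)c(OCc3ccccc3)c(OC)c2)cc1OC
F7 | step 5 | (RS)-(4-hydroxy-3,5-dimethoxyphenyl)[(3R,4S)-3-hydroxy-4-(3,4-dimethoxybenzyl)-2-oxotetrahydrofuran-3-yl]methyl acetate | COc1ccc(C[C@H]2COC(=O)[C@]2(O)C(OC(C)=O)c2cc(OC)c(O)c(OC)c2)cc1OC
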